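The vessel is closed and stirred. Solid substrate lies in it, goes into solution as starting material, and the dissolved part reacts on.

| flask | solid substrate | remark | time |
|---|---|---|---|
| noon | 3 M | the very flask that is asked about, followed so far |  |
| flask | 3.0 M |  | 6.0 h |

noon run (percent of the solid substrate charged)

| time / min | solid substrate / % | target / % | starting material / % |
|---|---|---|---|
| 8.00 | 98.6 | 0 | 1.9 |
| 15.0 | 96.9 | 0 | 2.4 |
| 30.0 | 95.2 | 0.4 | 4.1 |
| 60.0 | 90.9 | 0 | 7.4 |
| 120 | 80.6 | 1.1 | 10.2 |

(scatter of a reading: 0.5 percentage points)

- solid, in amounts per volume of the solution: solid substrate
- the numbers in the tables scatter by 0.5 percentage points (one standard deviation)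
- at the start none of the solid substrate is in solution
- what has only dissolved of solid substrate counts as not reacted
- starting material means what is dissolved; the solid is not counted in it
- the reaction counts as stopped when no species that holds the solid substrate changes by six tenths of a point or more over the second half of the time

- the state of affairs at 6.0 h: stopped, and by what, or still going (for what has run out or reacted, a solid counts together with what of it has only dissolved) (all of the solid substrate has reacted / it is still moving / forward and back rates have come level)
- part of the solid substrate that has turned into other species by 6.0 h (what has only dissolved does not count)
- amount of target at 6.0 h, in percent of the solid substrate charged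
- amount of starting material at 6.0 h, in percent of the solid substrate charged

The bench rule for such a flask is a zero-order line: if the solid does not slow, [solid substrate] falls at a steady rate, and charge over rate is the clearing time. The noon run stands at 80.6% after 120 min, so I read a fall of 0.291 M h⁻¹ and a clearing time of 10.3 h. That is longer than the 6.0 h asked. I go to logarithms: the base-ten logarithm of time asked over clearing time is −0.235. I call this the clearing exponent. Below zero, the line still has solid at the time asked. At zero, the line meets empty and the rule stops.

The border of trust is nearer. The time asked is 3.00 times the last reading, so the line runs 0.477 of a power of ten past anything seen. A fall that slows lowers the exponent, so slowing leaves its sign negative, but it changes the amount of solid. I commit to 41.8% of solid substrate in this flask, and to a flask still moving.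

The forecast says it is still moving, with conversion 45%, target 15% and starting material 14%, on a solid “with no sign of slowing”.

The simulation of this flask gives it is still moving, with conversion 36.4%, target 4.89% and starting material 12.5%.

    starting material → intermediate (k = 0.0100 min⁻¹)
    intermediate ⇌ target (K = 0.840, k = 0.0118 min⁻¹)
    intermediate ⇌ isomer of the product (K = 2.95, k = 0.00493 min⁻¹)
    target → over-reaction product (k = 0.0121 min⁻¹)
    solid substrate ⇌ starting material, rate k5*(cs5 - [starting material]) while solid is left; crystals form when [starting material] > cs5 (solubility = 1.30 M, k = 0.00409 min⁻¹)

At 6.00 h this flask holds 51.1% of solid substrate, more than the line's 41.8%, and solid still stands in it, as the negative exponent says. I take the same fall in M per hour for the neighbour flask charged with 0.75 M: its smaller charge adds 0.602 to the exponent, which makes 0.367, above zero, and at 6.00 h that neighbour flask holds 0% of solid substrate.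

The data are calculated with made-up constants; the scatter is artificial.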